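**Plan**

Numbering follows the germacranolides: C1 ketone, C4=C5 (Z), C6 (lactone oxygen), C7, C8 (ester oxygen), C10 (tertiary carbinol), C11=C13, C12 lactone carbonyl.
Cuts: the C8 ester and the C1 ketone level last; then C12–O6 and C5–C6 together, because C6 is an allylic carbinol carbon between C5 of the Z alkene and C7 and its oxygen is the lactone oxygen; then C7–C8 (allylation) and C2–C3 (enolate alkylation).
Forward: the open chain C5→C13 is joined from (R)-citramalic acid (C1, C8–C10), an iodoallyl bromide (C3–C5 with the C4 methyl) and a Baylis–Hillman bromide (C6, C7, C11–C13); the ten-membered carbocycle closes first by alkenylchromium addition to the C6 aldehyde, the γ-lactone second, in the same step.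
Stereochemistry: C10 from citramalic acid; Z C4=C5 from anti-carbomagnesiation; the syn C7/C8 pair from a catalyst-controlled chromium allylation; C6 from C7 during ring closure.
C1 travels as a 1S carbinol (reagent-controlled reduction) tied to C10 as a cis-dioxolane and is oxidised at the end, because a free C1 ketone lies 1,5 to C5 and would capture the alkenylchromium as a cyclopentenol.

Key step: step 18

Remark: the aldehyde used in step 3 is taken as a purchasable reagent; ozonolysis of (Z)-1,4-bis(4-methoxybenzyloxy)but-2-ene gives it otherwise. Abbreviations: TMS, TES, TBS = trimethyl-, triethyl-, tert-butyldimethylsilyl; PMB = 4-methoxybenzyl; Dx = (4R,5S)-5-[(3Z)-4-iodo-3-methylbut-3-en-1-yl]-2,2,4-trimethyl-1,3-dioxolan-4-yl. CIP descriptors are given for the substituents actually present, so the label at C7 changes between R and S along the route although its geometry does not.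

**Route**

Step 1
Reactants: 1 prop-2-yn-1-ol
Product: 3 (Z)-3-iodo-2-methylprop-2-en-1-ol, via alkenylmagnesium alkoxide 2 (not isolated)
Conditions: MeMgBr (2.5 equiv), CuI (10 mol %), THF, −10 → 23 °C; then I2, −10 °C
Reagents that add atoms: methylmagnesium bromide, C[Mg]Br; iodine, II
Why: Copper-catalysed anti-carbomagnesiation of the propargylic alkoxide places magnesium cis to the CH2O group by chelation, and iodinolysis with retention gives the Z iodoalkene that becomes C4=C5.

Step 2
Reactants: 3 (Z)-3-iodo-2-methylprop-2-en-1-ol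
Product: 4 (Z)-3-bromo-1-iodo-2-methylprop-1-ene
Conditions: CBr4, PPh3, CH2Cl2, 0 °C
Reagents that add atoms: carbon tetrabromide, BrC(Br)(Br)Br
Why: Appel bromination of the primary allylic alcohol is an SN2 displacement that leaves the alkenyl iodide and the alkene geometry untouched.

Step 3
Reactants: 5 methyl acrylate; 6 2-[(4-methoxybenzyl)oxy]acetaldehyde
Product: 7 methyl 3-hydroxy-4-[(4-methoxybenzyl)oxy]-2-methylidenebutanoate (racemic)
Conditions: DABCO (0.5 equiv), 1,4-dioxane–H2O (1:1), 23 °C
Reagents that add atoms: none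
Why: Morita–Baylis–Hillman reaction of an acrylate with a reactive α-alkoxy aldehyde; the racemic carbinol centre is erased in step 4.

Step 4
Reactants: 7 Baylis–Hillman alcohol
Product: 8 methyl (2Z)-2-(bromomethyl)-4-[(4-methoxybenzyl)oxy]but-2-enoate
Conditions: NBS, Me2S, CH2Cl2, 0 → 23 °C
Reagents that add atoms: N-bromosuccinimide, O=C1CCC(=O)N1Br
Why: The alcohol is activated as an alkoxysulfonium salt and bromide attacks in the SN2' sense, giving the more stable 2-(bromomethyl)enoate with CH2OPMB trans to the ester (Z).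

Step 5
Reactants: 9 (R)-citramalic acid
Product: 10 2-[(4R)-2,2,4-trimethyl-5-oxo-1,3-dioxolan-4-yl]acetic acid
Conditions: 2,2-dimethoxypropane, TsOH·H2O (cat.), 23 °C
Reagents that add atoms: 2,2-dimethoxypropane, COC(C)(C)OC
Why: Acid-catalysed acetalisation ties the tertiary hydroxyl and the adjacent carboxyl into the five-membered dioxolanone, which differentiates the two acids and leaves the C8 acid free.

Step 6
Reactants: 10 dioxolanone acid
Product: 12 (3R)-3-hydroxy-3-methyloxolan-2-one, via hydroxyethyl dioxolanone 11 (not isolated)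
Conditions: BH3·SMe2, THF, 0 → 23 °C; aqueous work-up; TsOH·H2O (cat.), CH2Cl2, 23 °C
Reagents that add atoms: none
Why: Borane reduces the free carboxylic acid chemoselectively, and under acid catalysis the new primary alcohol transacylates the dioxolanone to the γ-lactone with loss of acetone; C10 is not touched.

Step 7
Reactants: 12 hydroxy lactone
Product: 13 (2R)-2,4-dihydroxy-N-methoxy-N,2-dimethylbutanamide
Conditions: Me(MeO)NH·HCl, Me3Al, CH2Cl2, 0 → 23 °C
Reagents that add atoms: N,O-dimethylhydroxylamine hydrochloride, CNOC.Cl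
Why: Aluminium amide aminolysis of the γ-lactone (Weinreb amide formation) opens the ring at the acyl carbon and makes C1 a ketone precursor.

Step 8
Reactants: 13 Weinreb amide diol
Product: 14 (2R)-N-methoxy-N,2-dimethyl-2,4-bis(triethylsilyloxy)butanamide
Conditions: Et3SiOTf, 2,6-lutidine, CH2Cl2, −78 → 0 °C
Reagents that add atoms: triethylsilyl triflate, CC[Si](CC)(CC)OS(=O)(=O)C(F)(F)F
Why: Silyl triflate with lutidine silylates the primary and the tertiary hydroxyl alike, which blocks relactonisation and removes the acidic protons before the organometallic steps.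

Step 9
Reactants: 14 bis-silyl Weinreb amide
Product: 15 (3R)-3-methyl-3,5-bis(triethylsilyloxy)pentan-2-one
Conditions: MeMgBr, THF, 0 °C
Reagents that add atoms: methylmagnesium bromide, C[Mg]Br
Why: Weinreb ketone synthesis, in which the chelated tetrahedral adduct stops at the methyl ketone that supplies C2.

Step 10
Reactants: 15 methyl ketone; 4 (Z)-3-bromo-1-iodo-2-methylprop-1-ene
Product: 17 (3R,7Z)-8-iodo-3,7-dimethyl-1,3-bis(triethylsilyloxy)oct-7-en-4-one, via lithium enolate 16 (not isolated)
Conditions: LiN(iPr)2, THF, −78 °C; then 4, DMPU, −78 → −30 °C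
Reagents that add atoms: none
Why: Only the methyl group is enolisable because C10 is quaternary, so the lithium enolate is regiodefined and SN2 alkylation by the primary allylic bromide forms C2–C3 with the Z iodoalkene intact.

Step 11
Reactants: 17 iodoalkenyl ketone
Product: 18 (3R,4S,7Z)-8-iodo-3,7-dimethyl-1,3-bis(triethylsilyloxy)oct-7-en-4-ol
Conditions: (R)-Me-CBS [(R)-1-methyl-3,3-diphenyltetrahydro-1H,3H-pyrrolo[1,2-c][1,3,2]oxazaborole] (0.2 equiv), catecholborane, toluene, −78 → −40 °C
Reagents that add atoms: none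
Why: Corey–Bakshi–Shibata reduction, in which the oxazaborolidine distinguishes the fully substituted C10 side from the CH2 side and should deliver hydride under reagent control to the 1S carbinol, the configuration that puts the C2 and C9 arms cis on the later dioxolane; catecholborane at low temperature spares the iodoalkene.

Step 12
Reactants: 18 secondary alcohol
Product: 20 2-Dx-ethan-1-ol, via triol 19 (not isolated)
Conditions: TsOH·H2O (cat.), MeOH, 23 °C; concentrate; 2,2-dimethoxypropane, acetone, 23 °C; Et3N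
Reagents that add atoms: 2,2-dimethoxypropane, COC(C)(C)OC
Why: Acid-catalysed methanolysis removes both triethylsilyl ethers and thermodynamic acetonide formation then selects the five-membered dioxolane of the C1/C10 diol, because the alternative 1,3-dioxane through O8 would carry a syn-axial methyl pair; the primary C8 hydroxyl stays free.

Step 13
Reactants: 20 dioxolane alcohol
Product: 21 2-Dx-acetaldehyde
Conditions: Dess–Martin periodinane, NaHCO3, CH2Cl2, 0 → 23 °C
Reagents that add atoms: none
Why: Dess–Martin oxidation of a primary alcohol stops at the aldehyde under buffered conditions that leave the dioxolane and the iodoalkene alone.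

Step 14
Reactants: 21 dioxolane aldehyde; 8 allylic bromide
Product: 23 methyl (3S,4R)-4-hydroxy-5-Dx-3-{[(4-methoxybenzyl)oxy]methyl}-2-methylidenepentanoate, via silyl ether 22 (not isolated)
Conditions: nickel-free CrCl2 (10 mol %), tridentate carbazole-1,8-bis(oxazoline) ligand (12 mol %, antipode that directs Si-face attack), Mn, iPr2NEt (0.3 equiv), Me3SiCl, THF, 23 °C; then citric acid, MeOH, 0 °C
Reagents that add atoms: none
Why: Chromium-catalysed asymmetric 2-(alkoxycarbonyl)allylation of Nozaki–Hiyama type, in which the allylchromium from 8 adds through a closed chair with the CH2OPMB group (held trans to the ester) axial, giving the syn C7/C8 pair, while the chiral chromium complex selects the Si face of the aldehyde to set 8R (the 1,3-anti preference of the β-alkoxy aldehyde points the same way); without nickel the alkenyl iodide is inert.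

Step 15
Reactants: 23 hydroxy ester
Product: 24 methyl (3S,4R)-4-(tert-butyldimethylsilyloxy)-5-Dx-3-{[(4-methoxybenzyl)oxy]methyl}-2-methylidenepentanoate
Conditions: tBuMe2SiOTf, 2,6-lutidine, CH2Cl2, −78 °C
Reagents that add atoms: tert-butyldimethylsilyl triflate, CC(C)(C)[Si](C)(C)OS(=O)(=O)C(F)(F)F
Why: Silyl triflate silylation of the hindered secondary alcohol at low temperature forestalls lactonisation of O8 onto the ester and installs a β-silyloxy group that resists elimination in the later aldehyde.

Step 16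
Reactants: 24 PMB ether
Product: 25 methyl (3S,4R)-4-(tert-butyldimethylsilyloxy)-5-Dx-3-(hydroxymethyl)-2-methylidenepentanoate
Conditions: DDQ, CH2Cl2–pH 7 phosphate buffer, 0 °C; no chromatography
Reagents that add atoms: none
Why: Oxidative cleavage of the 4-methoxybenzyl ether by DDQ (hydride abstraction, then hydrolysis of the oxocarbenium ion) is neutral, so the silyl ether, dioxolane, iodoalkene and acrylate persist and the γ-hydroxy ester meets neither acid nor base that would lactonise it.

Step 17
Reactants: 25 primary alcohol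
Product: 26 methyl (3R,4R)-4-(tert-butyldimethylsilyloxy)-5-Dx-3-formyl-2-methylidenepentanoate
Conditions: Dess–Martin periodinane, NaHCO3, CH2Cl2, 0 °C; used crude at once
Reagents that add atoms: none
Why: Dess–Martin oxidation in buffered CH2Cl2 forms the α-branched β,γ-unsaturated aldehyde without base, so C7 should not epimerise and the C11=C13 bond should not move into conjugation.

Step 18
Reactants: 26 iodoalkenyl aldehyde
Product: 29 (1S,4Z,6R,7S,8R,10R)-8-(tert-butyldimethylsilyloxy)-1,10-(isopropylidenedioxy)germacra-4,11(13)-dien-12,6-olide, via silyl ether 27 (not isolated), via hydroxy ester 28 (not isolated)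
Conditions: CrCl2 (20 mol %), NiCl2 (2 mol %), Me3SiCl (3 equiv), LiClO4, DMF, undivided cell, Al anode/Pt cathode, constant current, 23 °C, 26 added by syringe pump (2 mM final); aq. citric acid, THF; then CSA (cat.), CH2Cl2, 23 °C
Reagents that add atoms: none
Why: Zerovalent nickel inserts into the C5–I bond with retention of the Z geometry and passes the alkenyl group to trivalent chromium, the alkenylchromium adds 1,2 to the C6 aldehyde, Me3SiCl releases chromium as silyl ether 27 and the cathode returns it to the divalent state, so chromium turns over. The closest known reaction is the nickel/chromium Nozaki–Hiyama–Kishi alkenyl iodide–aldehyde macrocyclisation in its electroreductive, chromium-catalytic form. The carbocycle closes 10-exo-trig by this addition, helped by the cis-dioxolane that turns the C2 and C9 arms toward each other, and after desilylation the C6 hydroxyl closes the γ-lactone 5-exo-trig on the C12 methyl ester with loss of methanol. C6 is set by C7: C5, tethered through C8, approaches anti to the C8 arm with the acrylate gauche to the carbonyl oxygen (Felkin–Anh arrangement, reinforced by chromium bridging the aldehyde and ester oxygens), which should give 6R and hence the trans-fused lactone. The step needs the aldehyde to be the only carbonyl within reach of C5, which is why C1 is held as the dioxolane carbinol and the acrylate ester is left to the slower lactonisation, and it needs ring closure to outrun oligomerisation, which slow addition at millimolar concentration secures.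

Step 19
Reactants: 29 silyloxy lactone
Product: 30 (1S,4Z,6R,7R,8R,10R)-8-hydroxy-1,10-(isopropylidenedioxy)germacra-4,11(13)-dien-12,6-olide
Conditions: HF·pyridine, pyridine, THF, 0 → 23 °C
Reagents that add atoms: none
Why: Buffered fluoride cleaves the secondary silyl ether while the dioxolane, the lactone and the exocyclic methylene are stable.

Step 20
Reactants: 30 hydroxy lactone
Product: 31 (1S,4Z,6R,7R,8R,10R)-1,10-(isopropylidenedioxy)-8-(3-methylbutanoyloxy)germacra-4,11(13)-dien-12,6-olide
Conditions: 3-methylbutanoic anhydride, DMAP (4-(dimethylamino)pyridine), Et3N, CH2Cl2, 0 → 23 °C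
Reagents that add atoms: 3-methylbutanoic anhydride, CC(C)CC(=O)OC(=O)CC(C)C
Why: DMAP-catalysed acylation of the only free hydroxyl (C8) by the anhydride.

Step 21
Reactants: 31 isovalerate acetonide
Product: 32 (1S,4Z,6R,7R,8R,10R)-1,10-dihydroxy-8-(3-methylbutanoyloxy)germacra-4,11(13)-dien-12,6-olide
Conditions: AcOH–H2O (4:1), 40 °C
Reagents that add atoms: none
Why: Acid-catalysed hydrolysis of the isopropylidene ketal through its oxocarbenium ion; the ester, the lactone and the allylic C6–O bond should tolerate warm aqueous acetic acid.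

Step 22
Reactants: 32 diol
Product: 33 (4Z,6R,7R,8R,10R)-10-hydroxy-8-(3-methylbutanoyloxy)-1-oxogermacra-4,11(13)-dien-12,6-olide (CNP0105188.1)
Conditions: IBX, DMSO, 23 °C
Reagents that add atoms: none
Why: IBX oxidises the secondary C1 carbinol of the 1,2-diol to the α-hydroxy ketone without C–C cleavage, the tertiary C10 hydroxyl being inert.

**Compound list**

1 | prop-2-yn-1-ol | C#CCO | starting material
2 | bromomagnesium (Z)-3-(bromomagnesio)-2-methylprop-2-en-1-olate | C/C(CO[Mg]Br)=C/[Mg]Br | intermediate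
3 | (Z)-3-iodo-2-methylprop-2-en-1-ol | I/C=C(/C)CO | intermediate
4 | (Z)-3-bromo-1-iodo-2-methylprop-1-ene | I/C=C(/C)CBr | intermediate
5 | methyl acrylate | C=CC(=O)OC | starting material
6 | 2-[(4-methoxybenzyl)oxy]acetaldehyde | O=CCOCc1ccc(OC)cc1 | starting material
7 | methyl 3-hydroxy-4-[(4-methoxybenzyl)oxy]-2-methylidenebutanoate (racemic) | C=C(C(=O)OC)C(O)COCc1ccc(OC)cc1 | intermediate
8 | methyl (2Z)-2-(bromomethyl)-4-[(4-methoxybenzyl)oxy]but-2-enoate | BrC/C(C(=O)OC)=C\COCc1ccc(OC)cc1 | intermediate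
9 | (R)-citramalic acid, (2R)-2-hydroxy-2-methylbutanedioic acid | OC(=O)[C@](C)(O)CC(=O)O | starting material
10 | 2-[(4R)-2,2,4-trimethyl-5-oxo-1,3-dioxolan-4-yl]acetic acid | C[C@]1(CC(=O)O)OC(C)(C)OC1=O | intermediate
11 | (5R)-5-(2-hydroxyethyl)-2,2,5-trimethyl-1,3-dioxolan-4-one | C[C@]1(CCO)OC(C)(C)OC1=O | intermediate
12 | (3R)-3-hydroxy-3-methyloxolan-2-one | C[C@@]1(O)CCOC1=O | intermediate
13 | (2R)-2,4-dihydroxy-N-methoxy-N,2-dimethylbutanamide | CON(C)C(=O)[C@](C)(O)CCO | intermediate
14 | (2R)-N-methoxy-N,2-dimethyl-2,4-bis(triethylsilyloxy)butanamide | CON(C)C(=O)[C@](C)(O[Si](CC)(CC)CC)CCO[Si](CC)(CC)CC | intermediate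
15 | (3R)-3-methyl-3,5-bis(triethylsilyloxy)pentan-2-one | CC(=O)[C@](C)(O[Si](CC)(CC)CC)CCO[Si](CC)(CC)CC | intermediate
16 | lithium enolate of 15, lithium (3R)-3-methyl-3,5-bis(triethylsilyloxy)pent-1-en-2-olate | [Li]OC(=C)[C@](C)(O[Si](CC)(CC)CC)CCO[Si](CC)(CC)CC | intermediate
17 | (3R,7Z)-8-iodo-3,7-dimethyl-1,3-bis(triethylsilyloxy)oct-7-en-4-one | I/C=C(/C)CCC(=O)[C@](C)(O[Si](CC)(CC)CC)CCO[Si](CC)(CC)CC | intermediate
18 | (3R,4S,7Z)-8-iodo-3,7-dimethyl-1,3-bis(triethylsilyloxy)oct-7-en-4-ol | I/C=C(/C)CC[C@H](O)[C@](C)(O[Si](CC)(CC)CC)CCO[Si](CC)(CC)CC | intermediate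
19 | (3R,4S,7Z)-8-iodo-3,7-dimethyloct-7-ene-1,3,4-triol | I/C=C(/C)CC[C@H](O)[C@](C)(O)CCO | intermediate
20 | 2-[(4R,5S)-5-[(3Z)-4-iodo-3-methylbut-3-en-1-yl]-2,2,4-trimethyl-1,3-dioxolan-4-yl]ethan-1-ol | I/C=C(/C)CC[C@@H]1OC(C)(C)O[C@]1(C)CCO | intermediate
21 | 2-[(4R,5S)-5-[(3Z)-4-iodo-3-methylbut-3-en-1-yl]-2,2,4-trimethyl-1,3-dioxolan-4-yl]acetaldehyde | I/C=C(/C)CC[C@@H]1OC(C)(C)O[C@]1(C)CC=O | intermediate
22 | methyl (3S,4R)-5-Dx-3-{[(4-methoxybenzyl)oxy]methyl}-2-methylidene-4-(trimethylsilyloxy)pentanoate | I/C=C(/C)CC[C@@H]1OC(C)(C)O[C@]1(C)C[C@@H](O[Si](C)(C)C)[C@H](COCc2ccc(OC)cc2)C(=C)C(=O)OC | intermediate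
23 | methyl (3S,4R)-4-hydroxy-5-Dx-3-{[(4-methoxybenzyl)oxy]methyl}-2-methylidenepentanoate | I/C=C(/C)CC[C@@H]1OC(C)(C)O[C@]1(C)C[C@@H](O)[C@H](COCc2ccc(OC)cc2)C(=C)C(=O)OC | intermediate
24 | methyl (3S,4R)-4-(tert-butyldimethylsilyloxy)-5-Dx-3-{[(4-methoxybenzyl)oxy]methyl}-2-methylidenepentanoate | I/C=C(/C)CC[C@@H]1OC(C)(C)O[C@]1(C)C[C@@H](O[Si](C)(C)C(C)(C)C)[C@H](COCc2ccc(OC)cc2)C(=C)C(=O)OC | intermediate
25 | methyl (3S,4R)-4-(tert-butyldimethylsilyloxy)-5-Dx-3-(hydroxymethyl)-2-methylidenepentanoate | I/C=C(/C)CC[C@@H]1OC(C)(C)O[C@]1(C)C[C@@H](O[Si](C)(C)C(C)(C)C)[C@H](CO)C(=C)C(=O)OC | intermediate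
26 | methyl (3R,4R)-4-(tert-butyldimethylsilyloxy)-5-Dx-3-formyl-2-methylidenepentanoate | I/C=C(/C)CC[C@@H]1OC(C)(C)O[C@]1(C)C[C@@H](O[Si](C)(C)C(C)(C)C)[C@H](C=O)C(=C)C(=O)OC | intermediate
27 | methyl (1S,4Z,6R,7R,8R,10R)-8-(tert-butyldimethylsilyloxy)-1,10-(isopropylidenedioxy)-6-(trimethylsilyloxy)germacra-4,11(13)-dien-12-oate | [C@@H]4(O[Si](C)(C)C)/C=C(/C)CC[C@@H]1OC(C)(C)O[C@]1(C)C[C@@H](O[Si](C)(C)C(C)(C)C)[C@H]4C(=C)C(=O)OC | intermediate
28 | methyl (1S,4Z,6R,7S,8R,10R)-8-(tert-butyldimethylsilyloxy)-6-hydroxy-1,10-(isopropylidenedioxy)germacra-4,11(13)-dien-12-oate | [C@@H]4(O)/C=C(/C)CC[C@@H]1OC(C)(C)O[C@]1(C)C[C@@H](O[Si](C)(C)C(C)(C)C)[C@H]4C(=C)C(=O)OC | intermediate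
29 | (1S,4Z,6R,7S,8R,10R)-8-(tert-butyldimethylsilyloxy)-1,10-(isopropylidenedioxy)germacra-4,11(13)-dien-12,6-olide | C=C1C(=O)O[C@@H]2/C=C(/C)CC[C@@H]3OC(C)(C)O[C@]3(C)C[C@@H](O[Si](C)(C)C(C)(C)C)[C@@H]12 | intermediate
30 | (1S,4Z,6R,7R,8R,10R)-8-hydroxy-1,10-(isopropylidenedioxy)germacra-4,11(13)-dien-12,6-olide | C=C1C(=O)O[C@@H]2/C=C(/C)CC[C@@H]3OC(C)(C)O[C@]3(C)C[C@@H](O)[C@@H]12 | intermediate
31 | (1S,4Z,6R,7R,8R,10R)-1,10-(isopropylidenedioxy)-8-(3-methylbutanoyloxy)germacra-4,11(13)-dien-12,6-olide | C=C1C(=O)O[C@@H]2/C=C(/C)CC[C@@H]3OC(C)(C)O[C@]3(C)C[C@@H](OC(=O)CC(C)C)[C@@H]12 | intermediate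
32 | (1S,4Z,6R,7R,8R,10R)-1,10-dihydroxy-8-(3-methylbutanoyloxy)germacra-4,11(13)-dien-12,6-olide | C=C1C(=O)O[C@@H]2/C=C(/C)CC[C@H](O)[C@](C)(O)C[C@@H](OC(=O)CC(C)C)[C@@H]12 | intermediate
33 | (4Z,6R,7R,8R,10R)-10-hydroxy-8-(3-methylbutanoyloxy)-1-oxogermacra-4,11(13)-dien-12,6-olide (CNP0105188.1) | C=C1C(=O)O[C@@H]2/C=C(/C)CCC(=O)[C@](C)(O)C[C@@H](OC(=O)CC(C)C)[C@@H]12 | target

**Step count and risks**

Total steps: 22. Longest linear sequence: 18 steps (steps 5–22, from (R)-citramalic acid).

Step 18 (most likely to fail). The process at risk is attack of the alkenylchromium on the other face of the aldehyde, should the forming ring prefer a gauche C5–C6–C7–C8 arrangement, which ends in the cis-fused lactone; slow closure also gives the aldehyde time to lose its C7 configuration. The fallback sets out from 26 and rejoins the route at 29, and corrects C6 by an invertive lactonisation instead of a retentive acylation. The electrolysis is run as before but worked up without the acid treatment. The 6S silyl ether F1 is cleaved with aqueous citric acid to the 6S hydroxy ester F2. LiOH in THF–H2O then gives the 6S hydroxy acid F3. Mitsunobu lactonisation (PPh3, diisopropyl azodicarboxylate, toluene, 0 °C) closes the five-membered lactone with inversion at C6 and should give 29; the five-membered closure is expected to suppress SN2' attack.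

Step 14. The process at risk is E/Z equilibration of the allylchromium, or a mismatched catalyst–substrate pairing, eroding the syn relation or the face selectivity. The fallback sets out from 7 and 21 and rejoins at 23, replacing the chromium reagent by a configurationally fixed allylboron reagent. Alcohol 7 is acetylated (Ac2O, DMAP) to the acetate F4. CuCl-catalysed SN2' borylation with bis(pinacolato)diboron gives the allylboronate F5, with CH2OPMB trans to the ester. Allylboration of 21 (Sc(OTf)3 catalysis at low temperature, or a chiral binaphthyl hydrogen phosphate chosen for the Si face) passes through a closed chair that transmits the alkene geometry into the syn pair. It gives the borate F6, and aqueous work-up frees 23.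

Step 16. The process at risk is closure of the freed C6 hydroxyl onto the methyl ester (γ-lactone formation) before it can be oxidised. The fallback sets out from 5 and 21 and rejoins at 26, carrying C6 at the aldehyde oxidation level throughout.
- Methyl acrylate 5 and 2,2-dimethoxyacetaldehyde (DABCO) give the Baylis–Hillman acetal F7.
- NBS/Me2S converts it into the Z bromide F8.
- The chromium-catalysed allylation of 21 under the conditions of step 14 gives the silyl ether F9 and then the alcohol F10.
- tBuMe2SiOTf/2,6-lutidine gives the silyl ether F11.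
- Et3SiOTf/2,4,6-collidine followed by water cleaves the dimethyl acetal selectively in the presence of the dioxolane and should release 26 without a free C6 alcohol ever being formed.

Further compounds
F1 | step 18 | 6S epimer of silyl ether 27 | [C@H]4(O[Si](C)(C)C)/C=C(/C)CC[C@@H]1OC(C)(C)O[C@]1(C)C[C@@H](O[Si](C)(C)C(C)(C)C)[C@H]4C(=C)C(=O)OC
F2 | step 18 | 6S epimer of hydroxy ester 28 | [C@H]4(O)/C=C(/C)CC[C@@H]1OC(C)(C)O[C@]1(C)C[C@@H](O[Si](C)(C)C(C)(C)C)[C@H]4C(=C)C(=O)OC
F3 | step 18 | (1S,4Z,6S,8R,10R)-8-(tert-butyldimethylsilyloxy)-6-hydroxy-1,10-(isopropylidenedioxy)germacra-4,11(13)-dien-12-oic acid, C7 as in 28 | [C@H]4(O)/C=C(/C)CC[C@@H]1OC(C)(C)O[C@]1(C)C[C@@H](O[Si](C)(C)C(C)(C)C)[C@H]4C(=C)C(=O)O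
F4 | step 14 | methyl 3-acetoxy-4-[(4-methoxybenzyl)oxy]-2-methylidenebutanoate (racemic) | C=C(C(=O)OC)C(OC(C)=O)COCc1ccc(OC)cc1
F5 | step 14 | methyl (2E)-4-[(4-methoxybenzyl)oxy]-2-[(4,4,5,5-tetramethyl-1,3,2-dioxaborolan-2-yl)methyl]but-2-enoate | COC(=O)/C(CB1OC(C)(C)C(C)(C)O1)=C/COCc1ccc(OC)cc1
F6 | step 14 | pinacol borate of 23 at O8 | I/C=C(/C)CC[C@@H]1OC(C)(C)O[C@]1(C)C[C@@H](OB2OC(C)(C)C(C)(C)O2)[C@H](COCc2ccc(OC)cc2)C(=C)C(=O)OC
F7 | step 16 | methyl 3-hydroxy-4,4-dimethoxy-2-methylidenebutanoate (racemic) | C=C(C(=O)OC)C(O)C(OC)OC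
F8 | step 16 | methyl (2Z)-2-(bromomethyl)-4,4-dimethoxybut-2-enoate | BrC/C(C(=O)OC)=C\C(OC)OC
F9 | step 16 | methyl (3R,4R)-3-(dimethoxymethyl)-5-Dx-2-methylidene-4-(trimethylsilyloxy)pentanoate | I/C=C(/C)CC[C@@H]1OC(C)(C)O[C@]1(C)C[C@@H](O[Si](C)(C)C)[C@H](C(OC)OC)C(=C)C(=O)OC
F10 | step 16 | methyl (3R,4R)-3-(dimethoxymethyl)-4-hydroxy-5-Dx-2-methylidenepentanoate | I/C=C(/C)CC[C@@H]1OC(C)(C)O[C@]1(C)C[C@@H](O)[C@H](C(OC)OC)C(=C)C(=O)OC
F11 | step 16 | methyl (3R,4R)-4-(tert-butyldimethylsilyloxy)-3-(dimethoxymethyl)-5-Dx-2-methylidenepentanoate | I/C=C(/C)CC[C@@H]1OC(C)(C)O[C@]1(C)C[C@@H](O[Si](C)(C)C(C)(C)C)[C@H](C(OC)OC)C(=C)C(=O)OC
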